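**Strategy**

- Cuts: the C7 ketone goes back to a 7β-carbinol and the lactone O16–C15 bond to a 15,16-diol. The ring C bond O–C13 and the C8–O bond are then cut together, leaving a 7β-tert-butyl carbonate, an 8α,9α-epoxide and a (13R)-13,16-epoxide. Last come the C13=C14 bond (olefination) and the sclareol side chain.
- Enabling feature: the ring C oxygen is axial (α) on C9, trans-diaxial to the 8β-hydroxyl beside the C7 oxygen, and its other end is C13, which carries the oxygenated C16. O–C7, O–C8, O–C9–C13 and O–C16 are therefore a carbonate, an 8,9-epoxide and a 13,16-epoxide in latent form.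
- Forward: rings A and B come intact from (−)-sclareol. The chain is completed at C13 by Horner–Wadsworth–Emmons olefination. Ring C (O, C9, C11, C12, C13) and a temporary 7,8-carbonate ring close in the domino. Lactone ring D closes by oxidative lactonisation.
- Stereochemistry: C5 and C10 come from sclareol. C13 comes from a ligand-controlled directed epoxidation and one inversion. C9 comes from α-face epoxidation. C8 is set by inversion through the tethered carbonate. The 7β-carbinol (axial hydride delivery) is a relay that is erased at the end.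

Key step: step 12

Remark: labdane numbering is used throughout. The bishydroxamic acid ligand is used as the enantiomer that gives the (13R)-epoxide in step 6; this is to be verified at compound 9.

**Route**

Step 1
Reactants: 1 (−)-sclareol
Product: 2 8α-hydroxy-14,15-dinorlabdan-13-one
Conditions: KMnO4, acetone–H2O, 0 °C to rt
Reagents that add atoms: none
Why: Permanganate oxidative degradation of the tertiary vinyl carbinol removes C14 and C15 and leaves the C13 methyl ketone (its oxygen is the former 13-hydroxyl), while the tertiary 8α-hydroxyl and the saturated decalin are inert in cold acetone and no stereocentre is formed.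

Step 2
Reactants: 2 8α-hydroxy-14,15-dinorlabdan-13-one
Product: 3 14,15-dinorlabd-8-en-13-one
Conditions: PPh3, I2, CH2Cl2, rt
Reagents that add atoms: none
Why: Dehydration of a tertiary alcohol with the PPh3–I2 couple proceeds by E1 loss under equilibrating acidic conditions (HI forms in the flask), so the thermodynamically preferred tetrasubstituted C8=C9 alkene should result, and the C8 and C9 centres removed here are rebuilt later.

Step 3
Reactants: 3 14,15-dinorlabd-8-en-13-one; 4 triethyl phosphonoacetate
Product: 5 ethyl (13E)-labda-8,13-dien-15-oate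
Conditions: NaH, THF, 0 °C to reflux; silica chromatography to remove the 13Z isomer
Reagents that add atoms: none
Why: Horner–Wadsworth–Emmons olefination of the methyl ketone with the stabilised phosphonate anion should give mainly the E enoate (ester trans to the larger C12 chain), and only this isomer is kept because it alone has the C16 methyl cis to the ester, as the next step requires.

Step 4
Reactants: 5 ethyl (13E)-labda-8,13-dien-15-oate
Product: 7 ethyl labda-8,13(16)-dien-15-oate, via lithium dienolate 6 (not isolated)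
Conditions: LiN(iPr)2, DMPU, THF, −78 °C; then AcOH, −78 °C
Reagents that add atoms: none
Why: Deconjugative protonation of an enoate: the amide base removes a γ-proton from the group cis to the ester carbonyl (the C16 methyl of the E ester), and kinetic protonation of the resulting dienolate at the α-carbon C14 on cold acidic quench should give the β,γ-unsaturated ester with the 13(16)-methylidene group.

Step 5
Reactants: 7 ethyl labda-8,13(16)-dien-15-oate
Product: 8 labda-8,13(16)-dien-15-ol
Conditions: LiAlH4, Et2O, 0 °C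
Reagents that add atoms: none
Why: Hydride reduction of the non-conjugated ester to the primary alcohol, in which neither isolated alkene reacts and the short, cold exposure avoids base-induced reconjugation.

Step 6
Reactants: 8 labda-8,13(16)-dien-15-ol
Product: 9 (13R)-13,16-epoxylabd-8-en-15-ol
Conditions: Zr(OtBu)4 (cat.), trans-N,N'-dihydroxy-N,N'-bis(2,2-diphenylacetyl)cyclohexane-1,2-diamine (cat., antipode chosen for the (13R)-epoxide), DMPU, 4 Å MS, cumene hydroperoxide, toluene, 0 °C
Reagents that add atoms: cumene hydroperoxide, CC(C)(OO)c1ccccc1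
Why: Hydroxyl-directed catalytic asymmetric epoxidation of a homoallylic alcohol: the C15 alkoxide binds the zirconium–bishydroxamate so that only the nearby 13(16)-alkene is reached and the non-coordinating C8=C9 alkene is left alone, and the chiral ligand, not the remote decalin, selects the face that gives the (13R)-epoxide.

Step 7
Reactants: 9 (13R)-13,16-epoxylabd-8-en-15-ol
Product: 10 (13R)-15-(tert-butyldimethylsilyloxy)-13,16-epoxylabd-8-ene
Conditions: TBSCl, imidazole, CH2Cl2, 0 °C to rt
Reagents that add atoms: tert-butyldimethylsilyl chloride, CC(C)(C)[Si](C)(C)Cl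
Why: Standard silylation of a primary alcohol under mildly basic conditions that leave the epoxide closed, chosen because a silyl ether cannot act as a neighbouring group in the later acid step.

Step 8
Reactants: 10 (13R)-15-(tert-butyldimethylsilyloxy)-13,16-epoxylabd-8-ene
Product: 11 (13R)-15-(tert-butyldimethylsilyloxy)-13,16-epoxylabd-8-en-7-one
Conditions: CrO3, 3,5-dimethylpyrazole, CH2Cl2, −20 °C
Reagents that add atoms: chromium trioxide, O=[Cr](=O)=O
Why: Allylic C–H oxidation with the CrO3–3,5-dimethylpyrazole complex should convert the ring methylene C7 beside the tetrasubstituted alkene into the enone, since C11 is shielded by the quaternary C10 and the C17 methyl is a less reactive primary position, while the cold, non-acidic medium should spare the epoxide and the silyl ether.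

Step 9
Reactants: 11 (13R)-15-(tert-butyldimethylsilyloxy)-13,16-epoxylabd-8-en-7-one
Product: 12 (13R)-15-(tert-butyldimethylsilyloxy)-13,16-epoxylabd-8-en-7β-ol
Conditions: NaBH4, CeCl3·7H2O, MeOH, −78 to −40 °C
Reagents that add atoms: none
Why: Luche 1,2-reduction of the enone, in which the small cerium-modified borohydride adds to C7 along the axial trajectory from the α face of the half-chair ring B and so should give the pseudo-equatorial 7β-alcohol, the cold and short reaction leaving the epoxide intact.

Step 10
Reactants: 12 (13R)-15-(tert-butyldimethylsilyloxy)-13,16-epoxylabd-8-en-7β-ol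
Product: 13 (13R)-7β-(tert-butoxycarbonyloxy)-15-(tert-butyldimethylsilyloxy)-13,16-epoxylabd-8-ene
Conditions: Boc2O, DMAP (cat.), MeCN, rt
Reagents that add atoms: di-tert-butyl dicarbonate, CC(C)(C)OC(=O)OC(=O)OC(C)(C)C
Why: DMAP-catalysed acylation of the secondary allylic alcohol gives the mixed tert-butyl carbonate without touching the C7 configuration and installs the group that will later deliver oxygen to C8.

Step 11
Reactants: 13 (13R)-7β-(tert-butoxycarbonyloxy)-15-(tert-butyldimethylsilyloxy)-13,16-epoxylabd-8-ene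
Product: 14 (13R)-7β-(tert-butoxycarbonyloxy)-15-(tert-butyldimethylsilyloxy)-8α,9α:13,16-diepoxylabdane
Conditions: m-CPBA, NaHCO3, CH2Cl2, 0 °C
Reagents that add atoms: 3-chloroperbenzoic acid, OOC(=O)c1cccc(Cl)c1
Why: Prilezhaev epoxidation of the electron-rich tetrasubstituted alkene with buffered peracid should occur on the α face, anti to both the axial C10 methyl and the 7β-carbonate, which places the C9 oxygen α (and the C8 oxygen α, to be inverted next).

Step 12
Reactants: 14 (13R)-7β-(tert-butoxycarbonyloxy)-15-(tert-butyldimethylsilyloxy)-8α,9α:13,16-diepoxylabdane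
Product: 16 (13S)-15-(tert-butyldimethylsilyloxy)-16-hydroxy-9α,13-epoxylabdane-7β,8β-diyl carbonate, via 9α-hydroxy 7β,8β-carbonate 13,16-epoxide 15 (not isolated)
Conditions: BF3·OEt2 (0.5 equiv), CH2Cl2, −78 to −40 °C; Et3N, then aq. NaHCO3
Reagents that add atoms: none
Why: BF3 coordination of an epoxide oxygen starts a double epoxide opening in which the carbonyl oxygen of the 7β-carbonate attacks C8 from the β face, anti to the breaking C8–O bond (5-exo-tet, trans-diaxial), the tert-butyl group leaves as isobutene to give the cis-fused five-membered 7β,8β-carbonate, and the oxygen that stays on C9 (as in 15) attacks the tertiary C13 of the 13,16-epoxide (5-exo-tet) to close tetrahydrofuran ring C and free the C16 hydroxyl; if the side-chain epoxide is activated first the same two bonds form in the reverse order, so both sequences should give 16. The closest known reaction type is the Lewis-acid-promoted opening cascade of 1,5-diepoxides terminated by a tert-butyl carbonate, together with acid-catalysed 5-exo opening of 2,2-disubstituted epoxides at the more substituted carbon. C9 keeps its α oxygen because the C9–O bond is never broken, C8 is inverted from α-oxygen to β-oxygen by the backside attack that the tether from the 7β oxygen enforces, and C13 is inverted exactly once, so that the catalyst-set (13R)-epoxide becomes the (13S) spiro centre. The step needs attack at C8 rather than C9 and at C13 rather than C16: the first is secured by the five-membered tether (C9 would need a 6-endo closure and is a neopentyl centre shielded by C10) and by the trans-diaxial opening geometry, the second by the 5-exo geometry and the greater cationic character of tertiary C13. The silyl ether at C15 cannot participate, and the low temperature should hold back Meinwald and Wagner–Meerwein rearrangements of the two epoxides.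

Step 13
Reactants: 16 (13S)-15-(tert-butyldimethylsilyloxy)-16-hydroxy-9α,13-epoxylabdane-7β,8β-diyl carbonate
Product: 17 (13S)-15,16-dihydroxy-9α,13-epoxylabdane-7β,8β-diyl carbonate
Conditions: Bu4NF, AcOH, THF, 0 °C to rt
Reagents that add atoms: none
Why: Fluoride-mediated cleavage of the primary silyl ether, buffered with acetic acid so that the cyclic carbonate is not attacked by alkoxide.

Step 14
Reactants: 17 (13S)-15,16-dihydroxy-9α,13-epoxylabdane-7β,8β-diyl carbonate
Product: 18 (13S)-9α,13-epoxylabdane-7β,8β,15,16-tetraol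
Conditions: K2CO3 (cat.), MeOH, rt
Reagents that add atoms: none
Why: Base-catalysed methanolysis (transesterification) of the cyclic carbonate releases the 7β,8β-diol, and it is run while no lactone is present, so the β-alkoxy carbonyl motif that could open by retro-oxa-Michael reaction at C13 does not yet exist.

Step 15
Reactants: 18 (13S)-9α,13-epoxylabdane-7β,8β,15,16-tetraol
Product: 20 (13S)-7β,8β-dihydroxy-9α,13-epoxylabdan-15,16-olide, via 15,16-lactol 19 (not isolated)
Conditions: Cu(MeCN)4OTf (cat.), 2,2'-bipyridine, TEMPO, N-methylimidazole, air, MeCN, rt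
Reagents that add atoms: none
Why: Copper/nitroxyl-catalysed aerobic oxidative lactonisation of a 1,4-diol: the TEMPO-based oxidant is selective for primary alcohols and among them for the less hindered C15 carbinol over the neopentyl C16 carbinol beside quaternary C13, so oxidation at C15 followed by closure onto O16 gives lactol 19 and then the 15,16-olide (ring D), while the secondary C7 and tertiary C8 hydroxyls are untouched and no glycol-cleaving oxidant is present.

Step 16
Reactants: 20 (13S)-7β,8β-dihydroxy-9α,13-epoxylabdan-15,16-olide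
Product: 21 (13S)-8β-hydroxy-7-oxo-9α,13-epoxylabdan-15,16-olide (target CNP0208728.2)
Conditions: IBX, DMSO, rt
Reagents that add atoms: none
Why: IBX oxidation of the secondary 7β-alcohol to the ketone, a reagent that converts secondary–tertiary 1,2-diols into α-hydroxy ketones without C–C cleavage and whose neutral conditions avoid α-ketol shift and retro-oxa-Michael opening of the β-alkoxy lactone.

**Compound list**

1 | (−)-sclareol, (13R)-labd-14-ene-8α,13-diol | CC1(C)CCC[C@@]2(C)[C@H]1CC[C@@](C)(O)[C@@H]2CC[C@@](C)(O)C=C | starting material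
2 | 8α-hydroxy-14,15-dinorlabdan-13-one | CC1(C)CCC[C@@]2(C)[C@H]1CC[C@@](C)(O)[C@@H]2CCC(C)=O | intermediate
3 | 14,15-dinorlabd-8-en-13-one | CC1(C)CCC[C@@]2(C)[C@H]1CCC(C)=C2CCC(C)=O | intermediate
4 | triethyl phosphonoacetate | CCOC(=O)CP(=O)(OCC)OCC | starting material
5 | ethyl (13E)-labda-8,13-dien-15-oate | CC1(C)CCC[C@@]2(C)[C@H]1CCC(C)=C2CC/C(C)=C/C(=O)OCC | intermediate
6 | lithium dienolate of 5 (C16 methylidene, C14=C15 enolate) | CC1(C)CCC[C@@]2(C)[C@H]1CCC(C)=C2CCC(=C)C=C([O-])OCC.[Li+] | intermediate
7 | ethyl labda-8,13(16)-dien-15-oate | CC1(C)CCC[C@@]2(C)[C@H]1CCC(C)=C2CCC(=C)CC(=O)OCC | intermediate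
8 | labda-8,13(16)-dien-15-ol | CC1(C)CCC[C@@]2(C)[C@H]1CCC(C)=C2CCC(=C)CCO | intermediate
9 | (13R)-13,16-epoxylabd-8-en-15-ol | CC1(C)CCC[C@@]2(C)[C@H]1CCC(C)=C2CC[C@@]1(CCO)CO1 | intermediate
10 | (13R)-15-(tert-butyldimethylsilyloxy)-13,16-epoxylabd-8-ene | CC1(C)CCC[C@@]2(C)[C@H]1CCC(C)=C2CC[C@@]1(CCO[Si](C)(C)C(C)(C)C)CO1 | intermediate
11 | (13R)-15-(tert-butyldimethylsilyloxy)-13,16-epoxylabd-8-en-7-one | CC1(C)CCC[C@@]2(C)[C@H]1CC(=O)C(C)=C2CC[C@@]1(CCO[Si](C)(C)C(C)(C)C)CO1 | intermediate
12 | (13R)-15-(tert-butyldimethylsilyloxy)-13,16-epoxylabd-8-en-7β-ol | CC1(C)CCC[C@@]2(C)[C@H]1C[C@H](O)C(C)=C2CC[C@@]1(CCO[Si](C)(C)C(C)(C)C)CO1 | intermediate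
13 | (13R)-7β-(tert-butoxycarbonyloxy)-15-(tert-butyldimethylsilyloxy)-13,16-epoxylabd-8-ene | CC1(C)CCC[C@@]2(C)[C@H]1C[C@H](OC(=O)OC(C)(C)C)C(C)=C2CC[C@@]1(CCO[Si](C)(C)C(C)(C)C)CO1 | intermediate
14 | (13R)-7β-(tert-butoxycarbonyloxy)-15-(tert-butyldimethylsilyloxy)-8α,9α:13,16-diepoxylabdane | CC1(C)CCC[C@@]2(C)[C@H]1C[C@H](OC(=O)OC(C)(C)C)[C@@]3(C)O[C@@]23CC[C@@]1(CCO[Si](C)(C)C(C)(C)C)CO1 | intermediate
15 | (13R)-15-(tert-butyldimethylsilyloxy)-9α-hydroxy-13,16-epoxylabdane-7β,8β-diyl carbonate | CC1(C)CCC[C@@]2(C)[C@H]1C[C@@H]3OC(=O)O[C@]3(C)[C@]2(O)CC[C@@]1(CCO[Si](C)(C)C(C)(C)C)CO1 | intermediate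
16 | (13S)-15-(tert-butyldimethylsilyloxy)-16-hydroxy-9α,13-epoxylabdane-7β,8β-diyl carbonate | CC1(C)CCC[C@@]2(C)[C@H]1C[C@@H]3OC(=O)O[C@]3(C)[C@]21CC[C@@](CO)(CCO[Si](C)(C)C(C)(C)C)O1 | intermediate
17 | (13S)-15,16-dihydroxy-9α,13-epoxylabdane-7β,8β-diyl carbonate | CC1(C)CCC[C@@]2(C)[C@H]1C[C@@H]3OC(=O)O[C@]3(C)[C@]21CC[C@@](CO)(CCO)O1 | intermediate
18 | (13S)-9α,13-epoxylabdane-7β,8β,15,16-tetraol | CC1(C)CCC[C@@]2(C)[C@H]1C[C@H](O)[C@](C)(O)[C@]21CC[C@@](CO)(CCO)O1 | intermediate
19 | (13S)-9α,13:15,16-diepoxylabdane-7β,8β,15-triol (15,16-lactol, both C15 anomers) | CC1(C)CCC[C@@]2(C)[C@H]1C[C@H](O)[C@](C)(O)[C@]21CC[C@]2(COC(O)C2)O1 | intermediate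
20 | (13S)-7β,8β-dihydroxy-9α,13-epoxylabdan-15,16-olide | CC1(C)CCC[C@@]2(C)[C@H]1C[C@H](O)[C@](C)(O)[C@]21CC[C@]2(COC(=O)C2)O1 | intermediate
21 | (13S)-8β-hydroxy-7-oxo-9α,13-epoxylabdan-15,16-olide, CNP0208728.2 | CC1(C)CCC[C@@]2(C)[C@H]1CC(=O)[C@](C)(O)[C@]21CC[C@]2(COC(=O)C2)O1 | target

**Step count and risks**

Total step count: 16. Longest linear sequence: 16 steps, from (−)-sclareol 1 to 21 (phosphonate 4 enters in step 3).

The three steps most likely to fail:

1. Step 12 (domino). What may go wrong: Lewis-acid-induced rearrangement of either epoxide may outrun the two intramolecular openings. This could be a hydride shift in the 2,2-disubstituted side-chain epoxide, or ionisation at C9 followed by methyl or ring-bond migration. The tert-butyl group may also be lost before the carbonate has engaged C8.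
   Fallback: the two openings are uncoupled and the side-chain epoxide is brought in last. It sets out from 8 and comes back to the route at 17.
   - Silylation of 8 (TBSCl, imidazole) gives 15-(tert-butyldimethylsilyloxy)labda-8,13(16)-diene F1.
   - Allylic oxidation (CrO3, 3,5-dimethylpyrazole) gives 15-(tert-butyldimethylsilyloxy)labda-8,13(16)-dien-7-one F2.
   - Luche reduction gives the 7β-alcohol F3, and Boc2O/DMAP gives its tert-butyl carbonate F4.
   - One equivalent of m-CPBA at low temperature should epoxidise the more nucleophilic tetrasubstituted alkene on the α face to the 8α,9α-epoxide F5.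
   - BF3·OEt2 then has to perform only the simple carbonate opening of a single epoxide, giving the 9α-hydroxy-7β,8β-carbonate F6, with nothing acid-labile in the side chain.
   - Bu4NF/AcOH frees the C15 hydroxyl to give the 9α,15-diol carbonate F7.
   - The Zr(OtBu)4–bishydroxamic acid epoxidation of step 6 installs the (13R)-13,16-epoxide F8.
   - A trace of camphorsulfonic acid lets the 9α-hydroxyl open F8 at C13 (5-exo, inversion) to give 17.

2. Step 8 (allylic oxidation beside an epoxide). What may go wrong: the chromium reagent may open or rearrange the 2,2-disubstituted epoxide, or attack C11 or C17 instead of C7.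
   Fallback: the ketone is introduced before the epoxide exists. It sets out from 8 and comes back at 11.
   - Acetylation of 8 (Ac2O, pyridine) gives labda-8,13(16)-dien-15-yl acetate F9.
   - CrO3–3,5-dimethylpyrazole gives 7-oxolabda-8,13(16)-dien-15-yl acetate F10.
   - K2CO3/MeOH gives 15-hydroxylabda-8,13(16)-dien-7-one F11.
   - The directed zirconium epoxidation of step 6 gives (13R)-15-hydroxy-13,16-epoxylabd-8-en-7-one F12; the electron-poor enone alkene should not compete.
   - Silylation of F12 (TBSCl, imidazole) gives 11.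

3. Step 6 (asymmetric epoxidation). What may go wrong: poor facial selectivity. The two alkene substituents (the C12 chain and the carbinol arm) are sterically alike, and only the metal-bound hydroxyl distinguishes the faces. Chemoselectivity against the C8=C9 alkene may also erode at higher temperature.
   Fallback: catalyst control is given up for separation. It sets out from 8 and comes back at 9.
   - VO(acac)2/tert-butyl hydroperoxide (still hydroxyl-directed and chemoselective) should give 9 together with its epimer (13S)-13,16-epoxylabd-8-en-15-ol F13.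
   - The pair is esterified with 4-nitrobenzoyl chloride/pyridine to the crystalline, UV-active esters (13R)-13,16-epoxylabd-8-en-15-yl 4-nitrobenzoate F14 and (13S)-13,16-epoxylabd-8-en-15-yl 4-nitrobenzoate F15.
   - The esters are separated by crystallisation or preparative HPLC.
   - Methanolysis of F14 (K2CO3, MeOH) returns 9.

**Further compounds**

F1 | step 12 | 15-(tert-butyldimethylsilyloxy)labda-8,13(16)-diene | CC1(C)CCC[C@@]2(C)[C@H]1CCC(C)=C2CCC(=C)CCO[Si](C)(C)C(C)(C)C
F2 | step 12 | 15-(tert-butyldimethylsilyloxy)labda-8,13(16)-dien-7-one | CC1(C)CCC[C@@]2(C)[C@H]1CC(=O)C(C)=C2CCC(=C)CCO[Si](C)(C)C(C)(C)C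
F3 | step 12 | 15-(tert-butyldimethylsilyloxy)labda-8,13(16)-dien-7β-ol | CC1(C)CCC[C@@]2(C)[C@H]1C[C@H](O)C(C)=C2CCC(=C)CCO[Si](C)(C)C(C)(C)C
F4 | step 12 | 7β-(tert-butoxycarbonyloxy)-15-(tert-butyldimethylsilyloxy)labda-8,13(16)-diene | CC1(C)CCC[C@@]2(C)[C@H]1C[C@H](OC(=O)OC(C)(C)C)C(C)=C2CCC(=C)CCO[Si](C)(C)C(C)(C)C
F5 | step 12 | 7β-(tert-butoxycarbonyloxy)-15-(tert-butyldimethylsilyloxy)-8α,9α-epoxylabd-13(16)-ene | CC1(C)CCC[C@@]2(C)[C@H]1C[C@H](OC(=O)OC(C)(C)C)[C@@]3(C)O[C@@]23CCC(=C)CCO[Si](C)(C)C(C)(C)C
F6 | step 12 | 15-(tert-butyldimethylsilyloxy)-9α-hydroxylabd-13(16)-ene-7β,8β-diyl carbonate | CC1(C)CCC[C@@]2(C)[C@H]1C[C@@H]3OC(=O)O[C@]3(C)[C@]2(O)CCC(=C)CCO[Si](C)(C)C(C)(C)C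
F7 | step 12 | 9α,15-dihydroxylabd-13(16)-ene-7β,8β-diyl carbonate | CC1(C)CCC[C@@]2(C)[C@H]1C[C@@H]3OC(=O)O[C@]3(C)[C@]2(O)CCC(=C)CCO
F8 | step 12 | (13R)-9α,15-dihydroxy-13,16-epoxylabdane-7β,8β-diyl carbonate | CC1(C)CCC[C@@]2(C)[C@H]1C[C@@H]3OC(=O)O[C@]3(C)[C@]2(O)CC[C@@]1(CCO)CO1
F9 | step 8 | labda-8,13(16)-dien-15-yl acetate | CC1(C)CCC[C@@]2(C)[C@H]1CCC(C)=C2CCC(=C)CCOC(C)=O
F10 | step 8 | 7-oxolabda-8,13(16)-dien-15-yl acetate | CC1(C)CCC[C@@]2(C)[C@H]1CC(=O)C(C)=C2CCC(=C)CCOC(C)=O
F11 | step 8 | 15-hydroxylabda-8,13(16)-dien-7-one | CC1(C)CCC[C@@]2(C)[C@H]1CC(=O)C(C)=C2CCC(=C)CCO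
F12 | step 8 | (13R)-15-hydroxy-13,16-epoxylabd-8-en-7-one | CC1(C)CCC[C@@]2(C)[C@H]1CC(=O)C(C)=C2CC[C@@]1(CCO)CO1
F13 | step 6 | (13S)-13,16-epoxylabd-8-en-15-ol | CC1(C)CCC[C@@]2(C)[C@H]1CCC(C)=C2CC[C@]1(CCO)CO1
F14 | step 6 | (13R)-13,16-epoxylabd-8-en-15-yl 4-nitrobenzoate | CC1(C)CCC[C@@]2(C)[C@H]1CCC(C)=C2CC[C@@]1(CCOC(=O)c3ccc(cc3)[N+](=O)[O-])CO1
F15 | step 6 | (13S)-13,16-epoxylabd-8-en-15-yl 4-nitrobenzoate | CC1(C)CCC[C@@]2(C)[C@H]1CCC(C)=C2CC[C@]1(CCOC(=O)c3ccc(cc3)[N+](=O)[O-])CO1
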